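**Assumptions:** the target SMILES decodes as (2S), which is natural (–)-glabrol. 7-Hydroxychromone and the (S)-bisphosphine ligand are taken as catalogue items.

## Retrosynthetic overview
1. Glabrol ⇒ twofold aromatic Claisen of the (S)-7,4'-bis(1,1-dimethylallyl) ether of liquiritigenin. Both prenyl groups and both free phenols appear in the last step, and these ethers are the only "protecting groups".
2. Bis-ether ⇒ C2–C1' bond by Rh-catalysed enantioselective 1,4-arylation of an intact chromone with an arylboronic acid. This sets C2 directly and avoids the chalcone/oxa-Michael route.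
3. Both coupling partners ⇒ Pd-catalysed O-tert-prenylation of 7-hydroxychromone and 4-bromophenol with one shared carbonate reagent.
4. Ring order: no ring is built. Rings A and C are bought as the chromone, ring B is attached at C2, and the pyranone becomes the (S)-dihydropyranone in the key step.

## Forward route

**Step 1**
Reactants: 1, 2-methylbut-3-en-2-ol
Product: 2, tert-butyl (2-methylbut-3-en-2-yl) carbonate
Conditions: n-BuLi (1.05 equiv), THF, 0 °C; then Boc2O, 0 °C → rt
Reagents that add atoms: di-tert-butyl dicarbonate, CC(C)(C)OC(=O)OC(=O)OC(C)(C)C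
Why: O-acylation of a lithium tertiary alkoxide (carbonate formation) gives a tertiary allylic carbonate that ionises readily with Pd(0); no stereocentre.

**Step 2**
Reactants: 3, 7-hydroxy-4H-chromen-4-one; 2
Product: 4, 7-(2-methylbut-3-en-2-yloxy)-4H-chromen-4-one
Conditions: 2 (2.5 equiv), Pd(PPh3)4 (5 mol %), THF, 0–4 °C, 12 h; Et3N-deactivated SiO2, store cold
Reagents that add atoms: compound 2 (delivers the C5H9 unit), C=CC(C)(C)OC(=O)OC(C)(C)C
Why: Tsuji–Trost O-allylation, in which Pd(0) ionises 2 with loss of CO2, the released t-BuO⁻ deprotonates the acidic 7-OH, and the phenoxide attacks the more substituted π-allyl terminus under cold kinetic control to give the tertiary ether, as known for hydroxyxanthone-type phenols; no stereocentre.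

**Step 3**
Reactants: 5, 4-bromophenol; 2
Product: 6, 1-bromo-4-(2-methylbut-3-en-2-yloxy)benzene
Conditions: 2 (2 equiv), Pd(PPh3)4 (3 mol %), THF, 0–4 °C, 12 h
Reagents that add atoms: compound 2, C=CC(C)(C)OC(=O)OC(C)(C)C
Why: the same kinetic, branched-selective Tsuji–Trost etherification applies, and carbonate ionisation at 0 °C is far faster than oxidative addition of Pd(PPh3)n into an electron-rich aryl bromide; no stereocentre.

**Step 4**
Reactants: 6
Product: 7, [4-(2-methylbut-3-en-2-yloxy)phenyl]boronic acid
Conditions: n-BuLi, THF, –78 °C; B(Oi-Pr)3, –78 °C → 0 °C; sat. aq NH4Cl (no mineral acid)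
Reagents that add atoms: triisopropyl borate, CC(C)OB(OC(C)C)OC(C)C; water, O
Why: Br/Li exchange followed by borate trapping and hydrolysis works here because the ether carbon is quaternary (no α-H, no Wittig pathway) and the near-neutral quench spares the acid-labile tertiary allyl ether; no stereocentre.

**Step 5 (key step)**
Reactants: 4; 7 (1.8 equiv)
Product: 8, (2S)-7-(2-methylbut-3-en-2-yloxy)-2-[4-(2-methylbut-3-en-2-yloxy)phenyl]-2,3-dihydro-4H-chromen-4-one
Conditions: [RhCl(C2H4)2]2 (1.5 mol %), (S)-MeO-F12-BIPHEP [(S)-6,6'-dimethoxy-2,2'-bis{bis(3,4,5-trifluorophenyl)phosphino}biphenyl] (3.3 mol %), aq KOH (10 mol %), PhMe/H2O 10:1, 25 °C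
Reagents that add atoms: compound 7 (aryl donor), C=CC(C)(C)Oc1ccc(B(O)O)cc1 (the C3–H comes from water)
Why: Hayashi–Miyaura asymmetric 1,4-addition to a chromone, in which the electron-poor (S)-biaryl bisphosphine makes Ar–Rh insertion fast at rt (so the Rh enolate is protonated before β-aryloxide ring opening) and its quadrant model delivers the aryl to the Re face of C2 (O1 > C3 > H) to give (2S), the same spatial sense as (S)-BINAP giving (S)-3-arylcyclohexanone; the neopentyl-type vinyl groups cannot isomerise and insert much more slowly than the enone.

**Step 6**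
Reactants: 8
Product: 9, glabrol, (2S)-7-hydroxy-2-[4-hydroxy-3-(3-methylbut-2-enyl)phenyl]-8-(3-methylbut-2-enyl)-2,3-dihydro-4H-chromen-4-one
Conditions: N,O-bis(trimethylsilyl)acetamide (6 equiv), degassed m-xylene (0.02 M), 140 °C, sealed tube, 6–8 h; then MeOH/10 % aq citric acid, rt, 15 min
Reagents that add atoms: none (the TMS groups from BSA are transient and lost in the work-up)
Why: twofold aromatic Claisen [3,3] rearrangement, in which the B-ring ether has two equivalent ortho sites (giving 3'-prenyl), the 7-O ether migrates to C8 because C7–C8 has the higher double-bond character (the established preference for 7-allyloxy-chromanones and coumarins), and in-situ O-silylation traps each new phenol to block chroman formation, acid-catalysed isoprene loss and phenol-assisted retro-oxa-Michael, so the untouched C2 stereocentre stays (S).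

**Control points:** measure ee by chiral HPLC on 8 and 9. Confirm absolute configuration by CD and rotation, since (2S)-flavanones are levorotatory. If the sense of induction is opposite, use the (R)-ligand.

## Compound list

| No. | Name | SMILES | Role |
|---|---|---|---|
| 1 | 2-methylbut-3-en-2-ol | C=CC(C)(C)O | starting material |
| 2 | tert-butyl (2-methylbut-3-en-2-yl) carbonate | C=CC(C)(C)OC(=O)OC(C)(C)C | intermediate |
| 3 | 7-hydroxy-4H-chromen-4-one | O=c1ccoc2cc(O)ccc12 | starting material |
| 4 | 7-(2-methylbut-3-en-2-yloxy)-4H-chromen-4-one | O=c1ccoc2cc(OC(C)(C)C=C)ccc12 | intermediate |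
| 5 | 4-bromophenol | Oc1ccc(Br)cc1 | starting material |
| 6 | 1-bromo-4-(2-methylbut-3-en-2-yloxy)benzene | C=CC(C)(C)Oc1ccc(Br)cc1 | intermediate |
| 7 | [4-(2-methylbut-3-en-2-yloxy)phenyl]boronic acid | C=CC(C)(C)Oc1ccc(B(O)O)cc1 | intermediate |
| 8 | (2S)-7,4'-bis(2-methylbut-3-en-2-yloxy)flavanone | C=CC(C)(C)Oc1ccc([C@@H]2CC(=O)c3ccc(OC(C)(C)C=C)cc3O2)cc1 | intermediate |
| 9 | (2S)-glabrol | CC(C)=CCc1cc([C@@H]2CC(=O)c3ccc(O)c(CC=C(C)C)c3O2)ccc1O | target |

## Summary
Total steps: 6.
Longest linear sequence: 5 (1 → 2 → 6 → 7 → 8 → 9).

**Three steps most likely to fail**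

1. **Step 6, double Claisen.** The risks are C6 versus C8 regiochemistry, isoprene loss from the electron-poor 7-O ether, and erosion of ee at 140 °C.
   Fallback: move both rearrangements ahead of the stereocentre.
   - Heat achiral 4 and 6 separately to give 7-hydroxy-8-prenylchromone and 4-bromo-2-prenylphenol, and separate any regioisomer at that stage.
   - Protect both as TBS ethers and borylate the bromide.
   - Run the same Rh arylation, then finish with Et3N·3HF.

2. **Step 5, asymmetric arylation.** The risks are a sluggish donor-substituted chromone, protodeboronation, Rh-enolate ring opening, and 1,2-over-addition.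
   Fallback: give up catalyst-controlled C–C bond formation. Make racemic 8 with an achiral catalyst such as [Rh(OH)(cod)]2, or from the chalcone. Then obtain (S)-8 by kinetic resolution through Noyori-type asymmetric transfer hydrogenation (Ru or Rh with TsDPEN, HCO2H/Et3N), which reduces the (R)-ketone to the flavan-4-ol and leaves (S)-8.

3. **Step 2, Pd O-tert-prenylation of the acidic 7-OH.** The main risk is Pd-mediated re-ionisation to the linear prenyl ether, with C-allylation as a second risk.
   Fallback: build the tertiary ether without π-allyl chemistry, which applies equally to 5 → 6.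
   - Carry out Cu-catalysed 1,1-dimethylpropargylation with 3-chloro-3-methylbut-1-yne, CuCl2 (cat.) and DBU in MeCN at 0 °C.
   - Follow with Lindlar semihydrogenation to give the 1,1-dimethylallyl ether.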